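## Retrosynthetic overview

- Feature (tetralin numbering: C1 bears the aryl group, ring A is C4a–C8a, ring B is C1–C4 with C4a and C8a): on ring B the hydroxymethyl carbons C9 (on C2) and C9′ (on C3) are cis to each other and trans to the C1 trimethoxyphenyl group. This is the pattern left by a syn addition to a C2=C3 alkene on the face away from that aryl group.
- C2–C9 and C3–C9′ are cut together by oxidative bis(methoxycarbonylation), leading back to (S)-1-aryl-1,4-dihydronaphthalene 15, two molecules of CO and two of MeOH. Ester reduction and debenzylation follow the key step.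
- Ring B is the only ring that is built. It is opened at C2=C3 by ring-closing metathesis to diene 14; ring A and the trimethoxyphenyl ring come from 1 and 12.
- The C1–aryl bond and the C1 stereocentre come from an anti-SN2′ arylation of (S)-allylic picolinate 11, whose carbinol centre is set by oxazaborolidine reduction of enone 9.
- The allyl group on C4a is placed by a para-Claisen shift from the oxygen on C7, starting from the 3-O-allyl ether of 2,3-dihydroxy-4-methoxybenzaldehyde 1.

Key step: step 10

## Route

Step 1
Reactants: 1 2,3-dihydroxy-4-methoxybenzaldehyde; 2 allyl bromide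
Product: 3 3-(allyloxy)-2-hydroxy-4-methoxybenzaldehyde
Conditions: NaH (2.2 equiv), DMSO, 20 °C; then 2 (1.0 equiv), 20 °C; aq. HCl
Reagents that add atoms: none
Why: Williamson etherification of the dianion, in which the 3-phenoxide (not conjugated with the formyl group and not held in its chelate) is the more nucleophilic oxygen, so that one equivalent of allyl bromide should alkylate O3 (the future oxygen on C7) and leave the 2-OH free.

Step 2
Reactants: 3 3-(allyloxy)-2-hydroxy-4-methoxybenzaldehyde
Product: 4 3-(allyloxy)-2-(benzyloxy)-4-methoxybenzaldehyde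
Conditions: BnBr (1.2 equiv), K2CO3, DMF, 60 °C
Reagents that add atoms: benzyl bromide, BrCc1ccccc1
Why: Williamson benzylation of the remaining hydrogen-bonded phenol under the carbonate/DMF conditions usual for salicylaldehydes, which leave the allyl ether and the aldehyde untouched.

Step 3
Reactants: 4 3-(allyloxy)-2-(benzyloxy)-4-methoxybenzaldehyde
Product: 7 6-allyl-2-(benzyloxy)-3-hydroxy-4-methoxybenzaldehyde, via ortho-dienone 5 (not isolated), via para-dienone 6 (not isolated)
Conditions: PhNEt2, 200 °C, sealed tube, argon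
Reagents that add atoms: none
Why: Aromatic para-Claisen rearrangement: both positions ortho to the allyl ether carry oxygen substituents, so the first [3,3] shift gives an ortho-dienone that cannot enolise, a Cope [3,3] shift relays the allyl group to the free para carbon (C6 of the aldehyde, the future C4a), and tautomerisation restores the phenol.

Step 4
Reactants: 7 6-allyl-2-(benzyloxy)-3-hydroxy-4-methoxybenzaldehyde
Product: 8 6-allyl-2,3-bis(benzyloxy)-4-methoxybenzaldehyde
Conditions: BnBr (1.5 equiv), K2CO3, tetrabutylammonium iodide (cat.), DMF, 70 °C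
Reagents that add atoms: benzyl bromide, BrCc1ccccc1
Why: Williamson benzylation of the flanked phenol, helped by iodide catalysis, gives the bis(benzyl) ether whose two protecting groups can be removed together in the last step.

Step 5
Reactants: 8 6-allyl-2,3-bis(benzyloxy)-4-methoxybenzaldehyde
Product: 9 (E)-4-[6-allyl-2,3-bis(benzyloxy)-4-methoxyphenyl]but-3-en-2-one
Conditions: Ph3P=CHC(O)CH3 (1.5 equiv), toluene, 110 °C
Reagents that add atoms: 1-(triphenylphosphoranylidene)propan-2-one, CC(=O)C=P(c1ccccc1)(c1ccccc1)c1ccccc1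
Why: Wittig olefination with a stabilised ylide, which tolerates the two ortho substituents of the aldehyde and should give the (E)-enone selectively.

Step 6
Reactants: 9 (E)-4-[6-allyl-2,3-bis(benzyloxy)-4-methoxyphenyl]but-3-en-2-one
Product: 10 (2S,3E)-4-[6-allyl-2,3-bis(benzyloxy)-4-methoxyphenyl]but-3-en-2-ol
Conditions: (R)-Me-CBS oxazaborolidine [(R)-1-methyl-3,3-diphenyltetrahydro-1H,3H-pyrrolo[1,2-c][1,3,2]oxazaborole] (0.2 equiv), catecholborane (1.5 equiv), toluene, −78 °C; MeOH, then aq. NaOH wash
Reagents that add atoms: none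
Why: Corey–Bakshi–Shibata reduction, in which the alkenyl group acts as the larger ketone substituent so that the (R)-oxazaborolidine should deliver hydride to give the (S)-carbinol, while catecholborane at −78 °C leaves the allyl group and the enone C=C bond alone.

Step 7
Reactants: 10 (2S,3E)-4-[6-allyl-2,3-bis(benzyloxy)-4-methoxyphenyl]but-3-en-2-ol
Product: 11 (2S,3E)-4-[6-allyl-2,3-bis(benzyloxy)-4-methoxyphenyl]but-3-en-2-yl pyridine-2-carboxylate
Conditions: picolinic acid (1.5 equiv), DCC (1.5 equiv), DMAP (0.1 equiv), CH2Cl2, 0 to 20 °C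
Reagents that add atoms: picolinic acid, OC(=O)c1ccccn1
Why: Steglich esterification acylates the oxygen without breaking the C–O bond, so the (S) centre is retained, and the neutral conditions avoid ionisation of the electron-rich allylic ester.

Step 8
Reactants: 11 (2S,3E)-4-[6-allyl-2,3-bis(benzyloxy)-4-methoxyphenyl]but-3-en-2-yl pyridine-2-carboxylate; 12 5-bromo-1,2,3-trimethoxybenzene
Product: 14 1-allyl-3,4-bis(benzyloxy)-5-methoxy-2-[(1S,2E)-1-(3,4,5-trimethoxyphenyl)but-2-en-1-yl]benzene, via (3,4,5-trimethoxyphenyl)magnesium bromide 13 (not isolated)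
Conditions: 12, Mg, THF, 40 °C; then 13 (3 equiv), CuBr·SMe2 (1.5 equiv), THF, −20 °C; 11, 0 °C
Reagents that add atoms: none
Why: Copper-mediated anti-SN2′ allylic substitution of an allylic picolinate with an aryl Grignard-derived copper reagent: the magnesium-chelated picolinoxy group directs the aryl group to the γ-carbon anti to the leaving group through the conformer with the carbinol hydrogen eclipsing the alkene, so the (S)-carbinol centre should be transferred to the (S)-diarylmethine centre (the future C1) with an (E)-propenyl group.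

Step 9
Reactants: 14 1-allyl-3,4-bis(benzyloxy)-5-methoxy-2-[(1S,2E)-1-(3,4,5-trimethoxyphenyl)but-2-en-1-yl]benzene
Product: 15 (S)-7,8-bis(benzyloxy)-6-methoxy-1-(3,4,5-trimethoxyphenyl)-1,4-dihydronaphthalene
Conditions: second-generation Grubbs catalyst (5 mol %), p-benzoquinone (10 mol %), CH2Cl2 (5 mM), 40 °C, argon
Reagents that add atoms: none
Why: Ring-closing metathesis joins the allyl group on C4a to the propenyl group on C1 with loss of propene and closes six-membered ring B at C2=C3, the benzoquinone additive suppressing ruthenium hydride-mediated alkene migration, and the C1 stereocentre is not involved.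

Step 10
Reactants: 15 (S)-7,8-bis(benzyloxy)-6-methoxy-1-(3,4,5-trimethoxyphenyl)-1,4-dihydronaphthalene; 16 carbon monoxide; 17 methanol
Product: 18 dimethyl (1S,2R,3S)-7,8-bis(benzyloxy)-6-methoxy-1-(3,4,5-trimethoxyphenyl)-1,2,3,4-tetrahydronaphthalene-2,3-dicarboxylate
Conditions: Pd(OCOCF3)2 (5 mol %), bis(2,6-dimethylphenylimino)acenaphthene (5.5 mol %), p-TsOH·H2O (5 mol %), p-benzoquinone (1.5 equiv), CO (4 bar), MeOH–THF 7:1, 20 °C
Reagents that add atoms: carbon monoxide, [C-]#[O+]; methanol, CO
Why: Oxidative bis(alkoxycarbonylation): a methoxycarbonyl complex of divalent palladium carrying the diimine ligand binds the C2=C3 alkene and inserts it in a syn fashion, CO inserts into the new alkyl–palladium bond, and methanolysis of the acyl complex releases diester 18 and zerovalent palladium, which p-benzoquinone and acid return to the divalent state. The closest known reaction type is the palladium–diimine-catalysed bis(methoxycarbonylation) of 1,2-disubstituted and cyclic alkenes with benzoquinone as oxidant, which is stereospecifically syn. No ring is closed: the two skeletal bonds C2–C9 and C3–C9′ are made on the existing ring B, each from one molecule of CO and one of methanol, so that two equivalents of 16 and two of 17 are consumed. The new stereocentres C2 and C3 are controlled by C1, because peri strain with the C8 benzyloxy group should hold the trimethoxyphenyl group pseudoaxial on the flattened boat of ring B, so that palladium and both ester carbons enter on the opposite face, which puts C9 trans to the aryl group and, through the syn insertion, C9′ cis to C9 (1S,2R,3S). The step needs facial selectivity and a preference for CO insertion over β-hydride loss toward C1 or C4 and over allylic C–H palladation, both of which would lead to a conjugated or aromatised ring B; the pseudoaxial aryl group provides the first, and 4 bar of CO at 20 °C, with the alkyl–palladium intermediate chelated by the first ester carbonyl, is expected to provide the second. Which alkene carbon is carbonylated first is irrelevant, since both receive the same group.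

Step 11
Reactants: 18 dimethyl (1S,2R,3S)-7,8-bis(benzyloxy)-6-methoxy-1-(3,4,5-trimethoxyphenyl)-1,2,3,4-tetrahydronaphthalene-2,3-dicarboxylate
Product: 19 [(1S,2R,3S)-7,8-bis(benzyloxy)-6-methoxy-1-(3,4,5-trimethoxyphenyl)-1,2,3,4-tetrahydronaphthalene-2,3-diyl]dimethanol
Conditions: LiAlH4 (3 equiv), THF, 0 °C; aq. potassium sodium tartrate (KNaC4H4O6) work-up
Reagents that add atoms: none
Why: Hydride reduction of both esters to primary alcohols, which at 0 °C is faster than enolisation so that the cis relationship at C2 and C3 should be kept, while benzyl and methyl ethers are inert.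

Step 12
Reactants: 19 [(1S,2R,3S)-7,8-bis(benzyloxy)-6-methoxy-1-(3,4,5-trimethoxyphenyl)-1,2,3,4-tetrahydronaphthalene-2,3-diyl]dimethanol
Product: 20 (1S,2R,3S)-2,3-bis(hydroxymethyl)-6-methoxy-1-(3,4,5-trimethoxyphenyl)-1,2,3,4-tetrahydronaphthalene-7,8-diol
Conditions: H2 (1 atm), 10% Pd/C, EtOAc–MeOH, 20 °C
Reagents that add atoms: none
Why: Catalytic hydrogenolysis of the two benzyl aryl ethers frees the phenols on C7 and C8, while the diarylmethine C1–H bond carries no leaving group and the three stereocentres are untouched.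

## Compound list

1 | 2,3-dihydroxy-4-methoxybenzaldehyde | COc1ccc(C=O)c(O)c1O | starting material
2 | allyl bromide | C=CCBr | starting material
3 | 3-(allyloxy)-2-hydroxy-4-methoxybenzaldehyde | COc1ccc(C=O)c(O)c1OCC=C | intermediate
4 | 3-(allyloxy)-2-(benzyloxy)-4-methoxybenzaldehyde | COc1ccc(C=O)c(OCc2ccccc2)c1OCC=C | intermediate
5 | ortho-dienone, 4-allyl-2-(benzyloxy)-4-methoxy-3-oxocyclohexa-1,5-diene-1-carbaldehyde | O=C1C(OC)(CC=C)C=CC(C=O)=C1OCc1ccccc1 | intermediate
6 | para-dienone, 6-allyl-2-(benzyloxy)-4-methoxy-3-oxocyclohexa-1,4-diene-1-carbaldehyde | O=C1C(OCc2ccccc2)=C(C=O)C(CC=C)C=C1OC | intermediate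
7 | 6-allyl-2-(benzyloxy)-3-hydroxy-4-methoxybenzaldehyde | COc1cc(CC=C)c(C=O)c(OCc2ccccc2)c1O | intermediate
8 | 6-allyl-2,3-bis(benzyloxy)-4-methoxybenzaldehyde | COc1cc(CC=C)c(C=O)c(OCc2ccccc2)c1OCc1ccccc1 | intermediate
9 | (E)-4-[6-allyl-2,3-bis(benzyloxy)-4-methoxyphenyl]but-3-en-2-one | CC(=O)/C=C/c1c(CC=C)cc(OC)c(OCc2ccccc2)c1OCc1ccccc1 | intermediate
10 | (2S,3E)-4-[6-allyl-2,3-bis(benzyloxy)-4-methoxyphenyl]but-3-en-2-ol | C[C@H](O)/C=C/c1c(CC=C)cc(OC)c(OCc2ccccc2)c1OCc1ccccc1 | intermediate
11 | (2S,3E)-4-[6-allyl-2,3-bis(benzyloxy)-4-methoxyphenyl]but-3-en-2-yl pyridine-2-carboxylate | C[C@H](OC(=O)c1ccccn1)/C=C/c1c(CC=C)cc(OC)c(OCc2ccccc2)c1OCc1ccccc1 | intermediate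
12 | 5-bromo-1,2,3-trimethoxybenzene | COc1cc(Br)cc(OC)c1OC | starting material
13 | (3,4,5-trimethoxyphenyl)magnesium bromide | COc1cc([Mg]Br)cc(OC)c1OC | intermediate
14 | 1-allyl-3,4-bis(benzyloxy)-5-methoxy-2-[(1S,2E)-1-(3,4,5-trimethoxyphenyl)but-2-en-1-yl]benzene | COc1cc(CC=C)c(c(OCc2ccccc2)c1OCc1ccccc1)[C@H](c1cc(OC)c(OC)c(OC)c1)/C=C/C | intermediate
15 | (S)-7,8-bis(benzyloxy)-6-methoxy-1-(3,4,5-trimethoxyphenyl)-1,4-dihydronaphthalene | COc1cc2c(c(OCc3ccccc3)c1OCc1ccccc1)[C@H](c1cc(OC)c(OC)c(OC)c1)C=CC2 | intermediate
16 | carbon monoxide | [C-]#[O+] | starting material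
17 | methanol | CO | starting material
18 | dimethyl (1S,2R,3S)-7,8-bis(benzyloxy)-6-methoxy-1-(3,4,5-trimethoxyphenyl)-1,2,3,4-tetrahydronaphthalene-2,3-dicarboxylate (esters cis to each other, trans to the aryl group) | COc1cc2c(c(OCc3ccccc3)c1OCc1ccccc1)[C@H](c1cc(OC)c(OC)c(OC)c1)[C@@H](C(=O)OC)[C@@H](C(=O)OC)C2 | intermediate
19 | [(1S,2R,3S)-7,8-bis(benzyloxy)-6-methoxy-1-(3,4,5-trimethoxyphenyl)-1,2,3,4-tetrahydronaphthalene-2,3-diyl]dimethanol | COc1cc2c(c(OCc3ccccc3)c1OCc1ccccc1)[C@H](c1cc(OC)c(OC)c(OC)c1)[C@@H](CO)[C@@H](CO)C2 | intermediate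
20 | (1S,2R,3S)-2,3-bis(hydroxymethyl)-6-methoxy-1-(3,4,5-trimethoxyphenyl)-1,2,3,4-tetrahydronaphthalene-7,8-diol (CNP0188980.1) | COc1cc2c(c(O)c1O)[C@H](c1cc(OC)c(OC)c(OC)c1)[C@@H](CO)[C@@H](CO)C2 | target

## Step count and risks

Total: 12 steps. Longest linear sequence: 12 steps (1 to 20); bromide 12 enters in step 8, and CO and methanol enter in step 10.

**Step 10 (key step).** Ring B may be aromatised or its alkene moved into conjugation, through allylic C–H palladation or β-hydride loss under the oxidising conditions, before the second carbonylation takes place. The facial bias exerted by the C1 aryl group may also be incomplete.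

Fallback: syn diboration without an oxidant, followed by one-carbon homologation of both C–B bonds. It sets out from 15 and comes back at 19, so that steps 10 and 11 are bypassed. Alkoxide-activated diboration with B2pin2 (Cs2CO3 cat., MeOH, THF, 70 °C) is a syn addition that accepts unstrained cyclic alkenes; it should take place anti to the aryl group and give 7,8-bis(benzyloxy)-6-methoxy-2,3-bis(pinacolboryl)-1-(3,4,5-trimethoxyphenyl)tetralin F1, with the boryl groups cis to each other and trans to the aryl group. Double Matteson homologation with LiCH2Cl, made in the flask from chloroiodomethane and n-BuLi (THF, −78 to 20 °C), should insert a methylene group into each C–B bond with retention at C2 and C3 and give the 2,3-bis(pinacolborylmethyl) compound F2. Oxidation with NaOH/H2O2 (THF, 0 °C) would then give diol 19.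

**Step 8.** Chirality transfer may be eroded by ionisation of the electron-rich secondary picolinate. The aryl group may also attack the α-carbon in place of the crowded benzylic γ-carbon.

Fallback: catalyst-controlled SN2′ arylation of an achiral primary phosphate, which has no stereocentre to lose. It sets out from 8 and comes back at 15. Horner–Wadsworth–Emmons olefination of 8 with triethyl phosphonoacetate (NaH, THF) would give ethyl (E)-3-[6-allyl-2,3-bis(benzyloxy)-4-methoxyphenyl]acrylate F3. Reduction with i-Bu2AlH (CH2Cl2, −78 °C) would give (E)-3-[6-allyl-2,3-bis(benzyloxy)-4-methoxyphenyl]prop-2-en-1-ol F4, and ClP(O)(OEt)2 with pyridine and DMAP would give (E)-3-[6-allyl-2,3-bis(benzyloxy)-4-methoxyphenyl]allyl diethyl phosphate F5. Copper-catalysed asymmetric allylic arylation of F5 with Grignard reagent 13 would give (S)-1-allyl-3,4-bis(benzyloxy)-5-methoxy-2-[1-(3,4,5-trimethoxyphenyl)allyl]benzene F6; the catalyst is CuCl with a C2-symmetric chiral N-heterocyclic carbene generated from its imidazolinium chloride (CH2Cl2–Et2O, −78 °C), and the ligand antipode would be selected on a test scale for the (S) product. Ring-closing metathesis of F6 with the second-generation Grubbs catalyst, with loss of ethylene, leads to 15.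

**Step 3.** Prolonged heating at 200 °C may cause decomposition or loss of the benzyl group. The Cope leg toward the carbon next to the formyl group may also stall.

Fallback: placement of the allyl group by directed ortho-metalation in place of a sigmatropic shift. It sets out from 1 and comes back at 8, so that steps 1 to 4 are bypassed. MOMCl and i-Pr2NEt (CH2Cl2) would give 4-methoxy-2,3-bis(methoxymethoxy)benzaldehyde F7. LiN(CH3)CH2CH2N(CH3)2 (THF, −20 °C) masks the aldehyde as the lithium α-amino alkoxide F8, which directs n-BuLi to the only C–H ortho to it and gives the ortho-lithiated α-amino alkoxide F9. Transmetalation with CuBr·SMe2, allylation with 2 and aqueous work-up would give 6-allyl-4-methoxy-2,3-bis(methoxymethoxy)benzaldehyde F10. Aqueous HCl in THF (50 °C) removes both acetals to give 6-allyl-2,3-dihydroxy-4-methoxybenzaldehyde F11, and BnBr/K2CO3 in DMF then gives 8.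

## Further compounds

F1 | step 10 | 7,8-bis(benzyloxy)-6-methoxy-2,3-bis(pinacolboryl)-1-(3,4,5-trimethoxyphenyl)tetralin, boryl groups cis to each other and trans to the aryl group, (S) at C1 | COc1cc2c(c(OCc3ccccc3)c1OCc1ccccc1)[C@H](c1cc(OC)c(OC)c(OC)c1)[C@@H](B1OC(C)(C)C(C)(C)O1)[C@@H](B1OC(C)(C)C(C)(C)O1)C2
F2 | step 10 | 7,8-bis(benzyloxy)-6-methoxy-2,3-bis(pinacolborylmethyl)-1-(3,4,5-trimethoxyphenyl)tetralin, same relative and absolute configuration | COc1cc2c(c(OCc3ccccc3)c1OCc1ccccc1)[C@H](c1cc(OC)c(OC)c(OC)c1)[C@@H](CB1OC(C)(C)C(C)(C)O1)[C@@H](CB1OC(C)(C)C(C)(C)O1)C2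
F3 | step 8 | ethyl (E)-3-[6-allyl-2,3-bis(benzyloxy)-4-methoxyphenyl]acrylate | CCOC(=O)/C=C/c1c(CC=C)cc(OC)c(OCc2ccccc2)c1OCc1ccccc1
F4 | step 8 | (E)-3-[6-allyl-2,3-bis(benzyloxy)-4-methoxyphenyl]prop-2-en-1-ol | OC/C=C/c1c(CC=C)cc(OC)c(OCc2ccccc2)c1OCc1ccccc1
F5 | step 8 | (E)-3-[6-allyl-2,3-bis(benzyloxy)-4-methoxyphenyl]allyl diethyl phosphate | CCOP(=O)(OCC)OC/C=C/c1c(CC=C)cc(OC)c(OCc2ccccc2)c1OCc1ccccc1
F6 | step 8 | (S)-1-allyl-3,4-bis(benzyloxy)-5-methoxy-2-[1-(3,4,5-trimethoxyphenyl)allyl]benzene | COc1cc(CC=C)c(c(OCc2ccccc2)c1OCc1ccccc1)[C@H](c1cc(OC)c(OC)c(OC)c1)C=C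
F7 | step 3 | 4-methoxy-2,3-bis(methoxymethoxy)benzaldehyde | COCOc1c(C=O)ccc(OC)c1OCOC
F8 | step 3 | lithium α-amino alkoxide from F7 and lithium N,N,N'-trimethylethylenediamide | [Li+].[O-]C(N(C)CCN(C)C)c1ccc(OC)c(OCOC)c1OCOC
F9 | step 3 | ortho-lithiated α-amino alkoxide (lithium on C6) | [Li]c1cc(OC)c(OCOC)c(OCOC)c1C(O[Li])N(C)CCN(C)C
F10 | step 3 | 6-allyl-4-methoxy-2,3-bis(methoxymethoxy)benzaldehyde | COCOc1c(C=O)c(CC=C)cc(OC)c1OCOC
F11 | step 3 | 6-allyl-2,3-dihydroxy-4-methoxybenzaldehyde | COc1cc(CC=C)c(C=O)c(O)c1O
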